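At early times the midnight run, in which starting complex meets incoming ligand, shows a gap: by 4.00 min starting complex has fallen by 11.2%, while complex with two exchanged reads 3.2%, less than that loss. So in the midnight run not every molecule that has left free starting complex has arrived by then, and its chances along the way are reckoned below.

all flasks: starting complex 24 mM
- dusk: incoming ligand 0.77 equiv; run made earlier
- noon: incoming ligand 1.6 equiv; run made earlier
- midnight: incoming ligand 2 equiv; run made earlier
- Tuesday's: incoming ligand 1.10 equiv; time 40 min
- Saturday's: incoming ligand 2.20 equiv; time 40 min

| run | time / min | complex with two exchanged / % | starting complex / % |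
|---|---|---|---|
| dusk | 1.50 | 0 | 98.4 |
| dusk | 4.00 | 0.8 | 96.4 |
| dusk | 8.00 | 1.7 | 91.1 |
| dusk | 20.0 | 5.8 | 80.8 |
| noon | 5.00 | 4.0 | 89.4 |
| noon | 10.0 | 6.8 | 78.9 |
| noon | 15.0 | 10.1 | 72.1 |
| noon | 20.0 | 12.9 | 64.9 |
| midnight | 1.50 | 0.9 | 95.1 |
| midnight | 4.00 | 3.2 | 88.8 |
| midnight | 8.00 | 8.7 | 78.9 |
| midnight | 20.0 | 14.1 | 60.2 |

(readings scatter by 1 percentage point)

- a reading or a percentage of complex with two exchanged counts all its forms, free or not
- a reading of starting complex is of its free form alone

- which of the two there is more of at the end, Tuesday's (complex with two exchanged / complex with three exchanged)
- which of the two there is more of at the end, Saturday's (complex with two exchanged / complex with three exchanged)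
- how much complex with two exchanged is there at the end, in percent of the starting complex charged: Tuesday's
- how much complex with two exchanged is there at the end, in percent of the starting complex charged: Saturday's

Take first the main step by itself, with each departing molecule arriving. Survival of starting complex is taken to follow the product of equivalents and time, so the midnight reading of 60.2% at 20.0 min is raised to the ratio of those products. Tuesday's then keeps 57.2% and Saturday's 32.7%, which gives 42.8% and 67.3% of complex with two exchanged.

Now add the stop on the way, where a molecule that has left starting complex may wait unread or go on. The midnight run at 20.0 min reads 35.4% for the arrival share, c(complex with two exchanged) over the charged starting complex no longer free. The dusk and noon runs read 30.2% and 36.8%. Saturday's charge lies near midnight's, so it takes that reading; Tuesday's lies between dusk's and noon's, so it takes their mean, 33.5%. The numbers drop to 14.3% for Tuesday's and 23.8% for Saturday's, on the assumption that the share holds from 20.0 min to 40 min.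

The rest, passage on to complex with three exchanged, is unread, but whatever of it had happened by 20.0 min already lies inside the share. Midnight's complex with two exchanged still rises from 8.7% to 14.1% at its last readings, so this reckoning leaves its numbers standing and expects complex with two exchanged to be the larger in both flasks.

The forecast also names complex with two exchanged for Tuesday's and complex with two exchanged for Saturday's, but its amounts are higher than this reckoning's: 23% and 38%. On the third complex it says: “The runs show little loss to three-exchanged, so it is only bounded, not measured.”

Tuesday's ends with 9.58% of complex with two exchanged against 0.140% of complex with three exchanged, and Saturday's with 17.6% against 0.632%.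

    starting complex + incoming ligand ⇌ leaving ligand + complex with one exchanged (K = 1.90, k = 0.610 /M/min)
    complex with one exchanged + incoming ligand ⇌ leaving ligand + complex with two exchanged (K = 0.201, k = 4.56 /M/min)
    starting complex + complex with two exchanged ⇌ idle adduct, settled at all times (K = 20.0 /M)
    complex with two exchanged + incoming ligand ⇌ leaving ligand + complex with three exchanged (K = 0.998, k = 0.0382 /M/min)

With 39% of its starting complex left free, Saturday's has an arrival share of 29.1% at 40 min, below the 35.4% carried over, while complex with one exchanged holds 39.5%. A neighbour of Saturday's is charged with 5.50 equiv of incoming ligand. The product rule leaves it 6.13% of starting complex, and the carried share then gives 33.2%. That flask keeps 12.9% of starting complex and holds 33.6% of complex with two exchanged.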